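**Numbering used throughout.** Ring atoms are numbered as in the target: C1 carries the ester carbon C7, C2 the hydroxyl, C3 is CH, C4 carries the methoxyl, C5 is CH, C6 carries the icosyl chain.

## The problem

Methyl 2-hydroxy-6-icosyl-4-methoxybenzoate (20) is one benzene ring with four different substituents at C1 (CO2Me), C2 (OH), C4 (OMe) and C6 (unbranched C20 chain). It has no stereocentre, so nothing has to be set or relayed and the task is purely regiochemical. Three things must come out right: the ester carbon C7 must sit on C1 between the hydroxyl-bearing C2 and the chain-bearing C6; the two meta oxygens must be differentiated, free at C2 and methylated at C4; and the chain, which has no functional handle, must reach C6 as one intact piece. The chain makes every intermediate waxy and poorly soluble in polar media, which favours steps with small, polar by-products. Several stages are fragile: the free 6-alkyl-2-hydroxy-4-methoxybenzoic acid loses CO2 on heating or in strong acid, the electron-rich ring is open to halogenation and oxidation at C3 and C5, and a strained cyclobutenone and a volatile ynol ether lie on the way. The feature that opens a ring synthesis is the meta triad C2(OH)–C3(H)–C4(OMe) beside the triad C5(H)–C6(alkyl)–C1: a ketene carbonyl carbon can become C2, an alkoxyalkyne can supply C3 and the already methylated C4, and a 3-alkylcyclobutenone can supply C5, C6 and C1. A ring made this way has its oxygens differentiated from the start and leaves C1 as a CH ortho to the free phenol and para to the methoxyl, the site a chelation-guided electrophile should choose for the ester carbon.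

## Retrosynthesis

**20 ⇒ 19 (O–CH3 bond of the ester).** The methyl ester is formed last from 2-hydroxy-6-icosyl-4-methoxybenzoic acid (19). One-pot oxidative esterification of the aldehyde was the neighbouring option, but it needs halogen or peroxide oxidants that would iodinate the ring or trigger Dakin cleavage. The forward step must methylate the carboxyl group and leave the hydrogen-bonded C2 phenol free, under conditions cold enough to avoid decarboxylation.

**19 ⇒ 18 (no skeletal bond; C7 lowered from acid to aldehyde).** Acid 19 is traced to 2-hydroxy-6-icosyl-4-methoxybenzaldehyde (18). The aldehyde is chosen as the carrier of C7 because it is stable, easy to purify, and lets the position of the new carbon be checked before going on. The forward oxidation must not chlorinate C3 or C5 and must deliver the acid without heat.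

**18 ⇒ 16 (C1–C7 bond).** Removing the formyl carbon gives 3-icosyl-5-methoxyphenol (16). The alternatives for attaching C7 compare as follows:
- Direct carboxylation of 16 with MeOMgOCO2Me is one step shorter and follows the same directing logic. It is, however, an equilibrium process on a monophenol whose reactive site is flanked by an alkyl group, and it yields the labile acid at about 120 °C, so it is kept as a reserve.
- Formylation without chelation (Vilsmeier–Haack, Gattermann) also attacks C5, para to the hydroxyl.
- Ortho-lithiation would go to C3, between the two oxygens.

A magnesium-mediated ortho-formylation is irreversible and confined to the two carbons ortho to the phenol. Of these, C1 is para to the methoxyl and should be the more nucleophilic.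

**16 ⇒ 7 + 11 (C2–C3 and C4–C5; C1–C2 is broken and re-made).** The benzene ring is opened to 3-icosylcyclobut-2-en-1-one (7) and methoxyethyne (11). The alternative of coupling a chain to a symmetrical 3,5-dimethoxyarene would require the two oxygens to be differentiated afterwards by a selective demethylation. The annulation produces the phenol and the methyl ether from different atoms, so they are distinct from the outset. Carrying C7 through the annulation on the CH2 carbon of the cyclobutenone would settle C1 in the same step, but a 3-alkylcyclobutenone bearing an ester on C4 has no dependable preparation, so C1 is left as CH. The precursors are a C24 enone without aromatic ring and a three-carbon ynol ether. The forward reaction must join them in one orientation only.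

**7 ⇒ 6 ⇒ 3 + 4 (C1–C2 and C3–C4 of the four-membered ring, after putting two chlorines back on C4).** Cyclobutenone 7 comes from 4,4-dichloro-3-icosylcyclobut-2-en-1-one (6). Compound 6 is the [2+2] adduct of docos-1-yne (3) with dichloroketene (5), which is generated from trichloroacetyl chloride (4). Ketene itself does not add to unactivated alkynes, and dichloroketene is the standard surrogate. The forward sequence requires the chain to end on C3 of the enone, and the dechlorination must spare the strained enone.

**3 ⇒ 1 + 2 (bond between the chain terminus and the alkyne).** Docos-1-yne is cut to 1-bromoicosane (1) and lithium acetylide ethylenediamine complex (2), both catalogue items. The C20 bromide brings the whole chain in one step.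

**11 ⇒ 8 (two C–H/C–X eliminations).** Methoxyethyne is not a stock item and is traced to 2-chloro-1,1-dimethoxyethane (8) by loss of methanol and HCl through 1-chloro-2-methoxyethene (9) and sodium methoxyethynide (10). The forward step must deliver a volatile, polymerizable ynol ether in usable form, so it is collected directly as a cold toluene solution.

## Roads not taken

**Alternative 1: aryne carbomagnesiation with acylative trapping.**
- Cut: the C6–chain bond and the C1–C7 bond, both on a ready-made dimethoxyarene.
- Forward key step: iodine–magnesium exchange on 1-bromo-2-iodo-3,5-dimethoxybenzene A1 and loss of bromide give 3,5-dimethoxybenzyne A2. Icosylmagnesium bromide A3 (from bromide 1) adds at the aryne carbon remote from the neighbouring methoxyl. The arylmagnesium so formed, held next to that methoxyl, is quenched with methyl chloroformate A4 to give methyl 2-icosyl-4,6-dimethoxybenzoate A5. Chelation-directed Lewis-acid cleavage of the methyl ether ortho to the ester would finish.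
- Merits: chain and ester carbon enter in one flask, and their positions are fixed by the inductive control a methoxyl exerts on aryne addition. The question of C1, the soft spot of the chosen plan, does not arise. The count is about four steps, roughly half that of the chosen plan.
- Weak points: primary alkyl Grignard reagents with β-hydrogens are poor aryne partners (hydride transfer to the aryne competes). The exchange reagent is itself an alkyl Grignard and can add in place of A3. The product arylmagnesium can add to a second aryne. A hindered 2,6-disubstituted arylmagnesium must then be acylated cleanly. All risk sits in one step with no intermediate at which to correct it, and the oxygens are made equal and then differentiated by demethylation.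
- Comparison: this road is shorter and safer at C1. The chosen plan sets against it steps of established type on closely related substrates and oxygens differentiated by the ring synthesis itself.

**Alternative 2: Dieckmann-built dihydroresorcylate, aromatized late.**
- Cut: ring bonds C1–C6 (Michael addition) and C3–C4 (Dieckmann condensation).
- Forward key step: methyl acetoacetate A7 adds to methyl (E)-tricos-2-enoate A6 to give dimethyl 2-acetyl-3-icosylpentanedioate A8. Methoxide then closes the acetyl methyl carbon onto the remote ester to give methyl trans-6-icosyl-2,4-dioxocyclohexane-1-carboxylate A9 (racemic; both centres vanish later). Dehydrogenation to the resorcylate (the compound A11 of alternative 3) and methylation of the 4-hydroxyl would finish.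
- Merits: C7 is on the right carbon from the start, the reagents are cheap, and the sequence is classical and scalable.
- Weak points: A6 must first be made from a C21 aldehyde. Conjugate addition to a β-alkyl enoate with a long chain is slow and reversible. Aromatization of the dione by halogenation–dehydrohalogenation is the classical bottleneck and can halogenate the ring. A selective methylation is still needed, though it is reliable because the 2-hydroxyl is chelated.
- Comparison: the step count is similar and the regiochemistry at C1 is better than in the chosen plan. The chosen plan sets against it aromaticity reached without an oxidant and the methyl ether delivered by the annulation.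

**Alternative 3: biomimetic triketo ester aldol aromatization.**
- Cut: ring bond C1–C6 by intramolecular aldol condensation.
- Forward key step: in weakly basic buffer the C2 methylene of methyl 3,5,7-trioxoheptacosanoate A10 adds to its C7 ketone. Loss of water and enolization give methyl 2,4-dihydroxy-6-icosylbenzoate A11, and 4-O-methylation finishes.
- Merits: the shortest route of all. Ester position and oxygen pattern are written into the chain, so no regiochemical question arises at C1.
- Weak points: A10 must be assembled by acylating a polyanion of a 3,5-dioxo ester with a C21 acyl donor, which is strongly basic multi-anion chemistry of moderate efficiency. A10 is a mixture of tautomers prone to premature cyclization. The desired aldol mode competes with Claisen closure to an acylphloroglucinol and with lactonization to a 4-hydroxy-2-pyrone, and the balance depends on pH and counter-ion.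
- Comparison: if A10 is in hand, this road is shorter and safer at C1 than the chosen plan. The chosen plan offers instead stable, isolable intermediates and a single predictable mode of ring closure.

Key step: step 5

Assumption: compounds 1, 2, 4 and 8 are taken as purchasable; cyclobutenone 7 and ynol ether 11 are not stock items and are made.

## Route

Step 1
Reactants: 1 1-bromoicosane; 2 lithium acetylide ethylenediamine complex
Product: 3 docos-1-yne
Conditions: LiC≡CH·H2NCH2CH2NH2 (excess), DMSO/THF, 15 °C → rt
Reagents that add atoms: none
Why: SN2 alkylation of an acetylide by a primary bromide, a standard route to long-chain 1-alkynes; at room temperature base-induced migration of the triple bond should not occur, and THF keeps the C20 bromide in solution.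

Step 2
Reactants: 3 docos-1-yne; 4 trichloroacetyl chloride
Product: 6 4,4-dichloro-3-icosylcyclobut-2-en-1-one, via dichloroketene 5 (not isolated)
Conditions: Cl3CCOCl, zinc–copper couple, Et2O/DME, rt → 35 °C
Reagents that add atoms: none
Why: Zinc reduces 4 to dichloroketene, which undergoes thermal [2+2] ketene–alkyne cycloaddition; the unsubstituted alkyne carbon bonds to the ketene carbonyl carbon, so the chain ends on C3 of the enone, and DME binds the ZnCl2 that would otherwise degrade the product.

Step 3
Reactants: 6 4,4-dichloro-3-icosylcyclobut-2-en-1-one
Product: 7 3-icosylcyclobut-2-en-1-one
Conditions: Zn dust, AcOH, TMEDA, EtOH/THF, 0 °C → rt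
Reagents that add atoms: none
Why: Zinc reductive dechlorination of an α,α-dichloroketone through zinc enolates protonated by acetic acid, established for 3-alkyl-4,4-dichlorocyclobutenones; TMEDA buffers the medium so that the strained enone is neither over-reduced nor opened.

Step 4
Reactants: 8 2-chloro-1,1-dimethoxyethane
Product: 11 methoxyethyne, via 1-chloro-2-methoxyethene 9 (not isolated), via sodium methoxyethynide 10 (not isolated)
Conditions: NaNH2 (3 equiv), liquid NH3, −33 °C; evaporate NH3; saturated aq NaCl, −20 °C; distil into cold toluene
Reagents that add atoms: none
Why: Base-induced double elimination (methanol, then HCl) from the chloroacetal, the standard preparation of alkoxyacetylenes; the third equivalent of NaNH2 holds the product as the non-volatile acetylide 10 until cold brine releases the ynol ether, which is used as a titrated cold toluene solution.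

Step 5
Reactants: 7 3-icosylcyclobut-2-en-1-one; 11 methoxyethyne
Product: 16 3-icosyl-5-methoxyphenol, via vinylketene 12 (not isolated), via vinylcyclobutenone 13 (not isolated), via dienylketene 14 (not isolated), via cyclohexadienone 15 (not isolated)
Conditions: 11 (excess, toluene solution), degassed toluene, sealed tube, 80 °C then 110 °C
Reagents that add atoms: none
Why: This is the Danheiser benzannulation, the known thermal union of cyclobutenones with alkoxyacetylenes to 3-alkoxyphenols. Heating opens 7 by a 4π electrocyclic reaction (breaking the future C1–C2 bond) to vinylketene 12, whose ketene C=C adds 11 in a [2+2] cycloaddition to give vinylcyclobutenone 13, forming C2–C3 and C4–C5. A second, reversible 4π opening of 13 gives dienylketene 14, of which only the isomer with the ketene-bearing carbon and the alkenyl group cis can react further. The benzene ring is closed by thermal 6π electrocyclization (disrotatory) of 14, which re-forms C1–C2 between the ketene carbon and the terminal CH2 to give cyclohexadienone 15, and tautomerization to phenol 16 makes the sequence irreversible. The selectivity needed is the orientation of the [2+2] step: the nucleophilic CH terminus of the ynol ether must bond to the electrophilic ketene carbonyl carbon, which the polarization of both partners dictates, so the methoxyl ends meta to the hydroxyl and the chain meta to both. No stereocentre is present in 16, and the transient one in 13 is erased on ring opening. Excess alkyne in a closed vessel is used to outrun dimerization of 12 and its capture by the product phenol.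

Step 6
Reactants: 16 3-icosyl-5-methoxyphenol
Product: 18 2-hydroxy-6-icosyl-4-methoxybenzaldehyde, via hydroxymethylphenol 17 (not isolated)
Conditions: MgCl2 (anhydrous), Et3N, (CH2O)n, THF, reflux; then 1 M HCl
Reagents that add atoms: paraformaldehyde (as formaldehyde), C=O
Why: Casnati–Skattebøl ortho-formylation: the magnesium phenoxide binds formaldehyde and delivers it through a six-membered transition state to an ortho carbon only, and the salicyl alkoxide 17 is oxidized to the aldehyde by hydride transfer to a second formaldehyde; of the two ortho sites C1 is para to the methoxyl and should be the more nucleophilic, as in the formylation of 3-methoxyphenol para to its methoxyl, while C5 is out of reach of the chelated electrophile.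

Step 7
Reactants: 18 2-hydroxy-6-icosyl-4-methoxybenzaldehyde
Product: 19 2-hydroxy-6-icosyl-4-methoxybenzoic acid
Conditions: NaClO2, H2NSO3H, THF/H2O, 0 °C → rt
Reagents that add atoms: sodium chlorite, [Na+].[O-]Cl=O
Why: Lindgren (Pinnick-type) chlorite oxidation, long used for free hydroxybenzaldehydes; sulfamic acid is both the proton source and the trap for the HOCl by-product that would otherwise chlorinate C3 or C5, and the cold, weakly acidic medium should spare the acid from decarboxylation.

Step 8
Reactants: 19 2-hydroxy-6-icosyl-4-methoxybenzoic acid
Product: 20 methyl 2-hydroxy-6-icosyl-4-methoxybenzoate
Conditions: Me3SiCHN2 (slight excess), toluene/MeOH, 0 °C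
Reagents that add atoms: (trimethylsilyl)diazomethane, C[Si](C)(C)C=[N+]=[N-]
Why: Esterification by diazomethane released through methanolysis of the protonated silyl diazoalkane; the carboxylic acid is far more acidic than the hydrogen-bonded C2 phenol, so with near-stoichiometric reagent at 0 °C the phenol should stay free.

## Compound list

1 | 1-bromoicosane | CCCCCCCCCCCCCCCCCCCCBr | starting material
2 | lithium acetylide ethylenediamine complex | [Li]C#C.NCCN | starting material
3 | docos-1-yne | CCCCCCCCCCCCCCCCCCCCC#C | intermediate
4 | trichloroacetyl chloride | ClC(=O)C(Cl)(Cl)Cl | starting material
5 | dichloroketene (formed in the flask, not isolated) | ClC(Cl)=C=O | intermediate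
6 | 4,4-dichloro-3-icosylcyclobut-2-en-1-one | CCCCCCCCCCCCCCCCCCCCC1=CC(=O)C1(Cl)Cl | intermediate
7 | 3-icosylcyclobut-2-en-1-one | CCCCCCCCCCCCCCCCCCCCC1=CC(=O)C1 | intermediate
8 | 2-chloro-1,1-dimethoxyethane (chloroacetaldehyde dimethyl acetal) | COC(CCl)OC | starting material
9 | 1-chloro-2-methoxyethene (E/Z mixture, not isolated) | COC=CCl | intermediate
10 | sodium methoxyethynide (not isolated) | [Na+].[C-]#COC | intermediate
11 | methoxyethyne (methoxyacetylene), kept as a cold toluene solution | COC#C | intermediate
12 | 3-icosylbuta-1,3-dien-1-one (vinylketene, not isolated) | CCCCCCCCCCCCCCCCCCCCC(=C)C=C=O | intermediate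
13 | 4-(docos-1-en-2-yl)-3-methoxycyclobut-2-en-1-one (racemic, not isolated) | CCCCCCCCCCCCCCCCCCCCC(=C)C1C(=O)C=C1OC | intermediate
14 | (3E)-5-icosyl-3-methoxyhexa-1,3,5-trien-1-one (dienylketene with C2 and C5 cis, not isolated) | CCCCCCCCCCCCCCCCCCCCC(=C)/C=C(/OC)C=C=O | intermediate
15 | 5-icosyl-3-methoxycyclohexa-2,4-dien-1-one (not isolated) | CCCCCCCCCCCCCCCCCCCCC1=CC(OC)=CC(=O)C1 | intermediate
16 | 3-icosyl-5-methoxyphenol | CCCCCCCCCCCCCCCCCCCCc1cc(O)cc(OC)c1 | intermediate
17 | 2-(hydroxymethyl)-3-icosyl-5-methoxyphenol (as its magnesium salt, not isolated) | CCCCCCCCCCCCCCCCCCCCc1cc(OC)cc(O)c1CO | intermediate
18 | 2-hydroxy-6-icosyl-4-methoxybenzaldehyde | CCCCCCCCCCCCCCCCCCCCc1cc(OC)cc(O)c1C=O | intermediate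
19 | 2-hydroxy-6-icosyl-4-methoxybenzoic acid | CCCCCCCCCCCCCCCCCCCCc1cc(OC)cc(O)c1C(=O)O | intermediate
20 | methyl 2-hydroxy-6-icosyl-4-methoxybenzoate | CCCCCCCCCCCCCCCCCCCCc1cc(OC)cc(O)c1C(=O)OC | target

## Step count and weakest steps

Total: 8 steps. Longest linear sequence: 7 steps (steps 1, 2, 3, 5, 6, 7, 8); step 4 is a one-step branch.

**Step 5 (key step).** The most likely failure is loss or polymerization of the volatile ynol ether before the cyclobutenone has opened. The ring opening needs about 80 °C, where 11 sits largely in the head space. At low alkyne concentration the vinylketene 12 then dimerizes or acylates the product phenol.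
Fallback: the annulation is abandoned for this intermediate, and the route is left at bromide 1. Commercial 1-bromo-3,5-dimethoxybenzene is converted with magnesium in THF into 3,5-dimethoxyphenylmagnesium bromide F1. F1 is coupled with 1 under Li2CuCl4 catalysis (Kochi-type coupling) to give 1-icosyl-3,5-dimethoxybenzene F2. Heating F2 with NaSEt in DMF removes one methyl group only, because the phenoxide formed resists a second cleavage. This returns to the route at phenol 16.

**Step 6.** The risk is incomplete site selectivity between the two carbons ortho to the phenol. Attack at C3, between the oxygens, competes if the steric shielding of C1 by the chain outweighs the para-methoxyl activation. Over-reaction to a dialdehyde is a second possibility.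
Fallback: phenol 16 is methylated (MeI, K2CO3, acetone) to the symmetrical 1-icosyl-3,5-dimethoxybenzene F2, in which both carbons next to the chain are equivalent. Vilsmeier–Haack formylation (POCl3, DMF), which avoids the position between two methoxyls, gives 2-icosyl-4,6-dimethoxybenzaldehyde F3. BCl3 in CH2Cl2 at low temperature then cleaves only the methyl ether chelated to the formyl group. This returns to the route at aldehyde 18.

**Step 7.** The risk is ring chlorination by hypochlorous acid at C3 or C5 if scavenging is too slow, and decarboxylation of the acid during work-up or concentration.
Fallback: the aldehyde stage is bypassed. Phenol 16 is carboxylated directly with MeOMgOCO2Me in DMF at about 120 °C, a chelation-controlled ortho-carboxylation of the kind used on alkylresorcinols and their monoethers, followed by cold dilute acid. This sets out from 16 and returns at acid 19, leaving out 18 (no new compound; F0).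

**Step 3.** The risk is over-reduction or ring opening and oligomerization of the strained enone during dechlorination and isolation, made worse by the poor solubility of waxy 6 in ethanol, which prolongs contact with zinc and acid.
Fallback: the four-membered ring is bought instead of built. Bromide 1 is converted with magnesium into icosylmagnesium bromide F4, which adds to the carbonyl group of commercial 3-ethoxycyclobut-2-en-1-one to give 3-ethoxy-1-icosylcyclobut-2-en-1-ol F5 (racemic). Dilute acid hydrolyses the enol ether with allylic transposition (Stork–Danheiser-type). This returns to the route at cyclobutenone 7 and leaves out steps 1 to 3.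

## Further compounds

F1 | step 5 | 3,5-dimethoxyphenylmagnesium bromide | COc1cc(OC)cc([Mg]Br)c1
F2 | step 5 | 1-icosyl-3,5-dimethoxybenzene | CCCCCCCCCCCCCCCCCCCCc1cc(OC)cc(OC)c1
F3 | step 6 | 2-icosyl-4,6-dimethoxybenzaldehyde | CCCCCCCCCCCCCCCCCCCCc1cc(OC)cc(OC)c1C=O
F0 | step 7 | none | none
F4 | step 3 | icosylmagnesium bromide | CCCCCCCCCCCCCCCCCCCC[Mg]Br
F5 | step 3 | 3-ethoxy-1-icosylcyclobut-2-en-1-ol (racemic) | CCCCCCCCCCCCCCCCCCCCC1(O)CC(OCC)=C1
A1 | alternative 1 | 1-bromo-2-iodo-3,5-dimethoxybenzene | COc1cc(OC)c(I)c(Br)c1
A2 | alternative 1 | 3,5-dimethoxybenzyne (1,2-didehydro-3,5-dimethoxybenzene) | COC1=CC(OC)=CC#C1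
A3 | alternative 1 | icosylmagnesium bromide | CCCCCCCCCCCCCCCCCCCC[Mg]Br
A4 | alternative 1 | methyl chloroformate | COC(=O)Cl
A5 | alternative 1 | methyl 2-icosyl-4,6-dimethoxybenzoate | CCCCCCCCCCCCCCCCCCCCc1cc(OC)cc(OC)c1C(=O)OC
A6 | alternative 2 | methyl (E)-tricos-2-enoate | CCCCCCCCCCCCCCCCCCCC/C=C/C(=O)OC
A7 | alternative 2 | methyl acetoacetate | CC(=O)CC(=O)OC
A8 | alternative 2 | dimethyl 2-acetyl-3-icosylpentanedioate (racemic mixture of diastereomers) | CCCCCCCCCCCCCCCCCCCCC(CC(=O)OC)C(C(C)=O)C(=O)OC
A9 | alternative 2 | methyl trans-6-icosyl-2,4-dioxocyclohexane-1-carboxylate (racemic) | CCCCCCCCCCCCCCCCCCCC[C@@H]1CC(=O)CC(=O)[C@H]1C(=O)OC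
A10 | alternative 3 | methyl 3,5,7-trioxoheptacosanoate | CCCCCCCCCCCCCCCCCCCCC(=O)CC(=O)CC(=O)CC(=O)OC
A11 | alternative 3 | methyl 2,4-dihydroxy-6-icosylbenzoate | CCCCCCCCCCCCCCCCCCCCc1cc(O)cc(O)c1C(=O)OC
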